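Remark on the chemistry (assumption): ring A is the benzo ring of the 2,3-dihydrobenzofuran (atoms O1, C2, C3, C3a, C4–C7, C7a), ring B is the aryl group on C2 and ring C is the resorcinol ring. Chain carbons of the polyketide are numbered from the ester carbon (chain C1) to the aryl-bearing alkene carbon (chain C9). Compounds 1, 3, 6, 9, 17, 19, 20 and 24 are taken as catalogue chemicals.

## Structural features

Gnetofuran A has three benzene rings. Ring A is fused to a dihydrofuran and carries a methoxy group on C7. Ring B (4-hydroxy-3-methoxyphenyl) sits on C2. Ring C (3,5-dihydroxyphenyl) is joined to C5 of ring A through an E-ethene bridge, and C3 bears a hydroxymethyl group. The only stereocentres, C2 (R) and C3 (S), are adjacent, both benzylic, and trans on the five-membered ring. The fragile elements are the electron-rich E-stilbene (isomerisation, acid-induced cyclisation, oxidation), the three phenolic hydroxyls, and the O1–C2 bond, which becomes a para-hydroxybenzyl aryl ether once the ring B phenol is free and can then open through a quinone methide. The real difficulty is to set C2 and C3 in the absolute sense beside two aryl groups on a 1,2,3,5-tetrasubstituted ring A, and then to carry that core through poly-β-carbonyl chemistry without loss of configuration or alkene geometry. The key step exploits the oxygen pattern of ring C: its six carbons correspond to chain C2–C7 of a 3,5,7-triketo ester, the two meta hydroxyls are the chain C3 and C5 ketone oxygens, and the ring bond between the carbon that temporarily carries a carboxyl group and the carbon that carries the ethene bridge is an aldol bond. The carboxyl group is the trace of the chain end and has to be removed afterwards.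

## Logic of the disconnections

31 is traced back to 30 and, through 29, to 28. Only an O–Si bond, two O–allyl bonds and the C–CO2 bond on ring C are involved. The carboxyl group is kept until the end because it is what activates the ring-forming aldol. The ring B phenol carries an allyl ether so that the same palladium step that opens the allyl ester also frees this phenol, and the primary alcohol carries a bulky silyl ether that fluoride removes. The gain is that no acid is needed once the stilbene and the para-oxygenated benzyl ether are present. The demand is a clean deallylation without C-allylation of the resorcinol and a decarboxylation that proceeds on mild warming.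

28 is cut in ring C between the ester-bearing carbon and the styryl-bearing carbon (chain C2–C7), and at the ester C–O bond, giving 23 and 24. The cut is made there because the aldol fold of a triketo ester produces the 1,3-dihydroxy pattern directly, with the alkene already in place. An aromatic ring is traded for a linear chain whose reactive end is masked as a dioxinone. The forward step must select one aldol mode among several possible cyclisations.

23 is cut between the enone carbonyl and the neighbouring methylene, giving 18 (activated as 22) and 21. The terminal carbanion of a β-dicarbonyl dianion is the most nucleophilic site, so this bond is a natural Claisen bond. The whole poly-carbonyl chain then comes from 21, which is cut the same way into 19 and 20. The forward acylation must go 1,2 and not 1,4 on an unsaturated acyl donor.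

18 is cut at the C=C bond into 16 and 17, and 16 is derived from 15 by changing the nitrile to the aldehyde. A condensation that ends with decarboxylation gives the E acid under thermodynamic control. The nitrile is chosen as the latent aldehyde because it also activates the ring closure that precedes it and survives borohydride. The demand is a single hydride addition to the nitrile.

15 is cut at the O1–C7a aryl ether bond, leading through 14 and 13 to 12. Cutting on the aryl side leaves the C2–O bond untouched, so the configuration made in the aldol is carried over with retention, and a syn aldol then maps onto the trans ring. The bicyclic core becomes an acyclic 1,3-diol derivative. The forward step needs fluoride as leaving group, the para cyano group as activator, the carbonyl reduced beforehand (no retro-aldol under base) and a protecting group on the primary oxygen that does not migrate.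

12 is cut at the C2–C3 bond into 8 (as 11) and 10, and 10 comes from 9. One C–C bond creates both adjacent stereocentres under auxiliary control. The forward step needs a Z enolate and high facial selectivity.

8 is cut at the N-acyl bond into 5 (as 7) and 6. 5 is traced through 4 to 2 and 3 by cutting the aryl–CH2 bond, and 2 to 1 by replacing C–B with C–H. The 1,2,3,5-substitution of ring A is thus reached from a simple commercial arene by sterically governed C–H borylation. The demand is regioselectivity for the position next to fluorine.

## Other disconnections considered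

Alternative 1: The cut is the C2–C3 bond of the dihydrofuran. In the forward step the aryldiazoacetate A2, in which the ring A oxygen carries the ring B benzyl group, is decomposed by Rh2(DOSP)4, with catalyst and lactamide auxiliary each taken as the enantiomer that leads to the dihydrobenzofuran ester A1. The rhodium carbenoid inserts into a benzylic ether C–H bond five atoms away, closes the five-membered ring and creates C2 and C3 together, giving A1. In its favour: one catalytic step forms the ring C–C bond and both stereocentres, and the bromine at C5 of A1 is a direct handle for cross-coupling, so ring C could be attached rather than built. Against it here: the cis/trans ratio of such insertions depends on catalyst and ester, so the trans ring may have to be secured by epimerisation at C3; high induction needs auxiliary and catalyst to be matched; a diazo compound has to be made and handled; electron-rich arenes invite cyclopropanation and ylide pathways; and the lactamide ester must later be reduced to the hydroxymethyl group. Comparison: in structure it addresses only the core, as do steps 1–9 of the chosen plan. In mechanism it sets the ring configuration through a carbenoid transition state, whereas the chosen plan fixes it by a syn aldol followed by a closure that does not touch C2, which is the more predictable of the two. In step economy Alternative 1 is at least the equal of the chosen plan for the core and would be the better plan overall if ring C were introduced by coupling at C5 of A1.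

Alternative 2: The cuts are the C2–ring B bond and the C3–C3a bond. In the forward step the ate complex formed from aryllithium A6 and the E-alkenylboronate A4 reacts with the ring A triflate A5 under Pd(OAc)2 and a MandyPhos ligand. The aryl–palladium species activates the alkene, ring B shifts from boron to the boron-bearing carbon, and reductive elimination joins C3 to C3a, giving A3 without closing a ring. In its favour: two skeletal bonds and two stereocentres arise in one catalytic, enantioselective, three-component step with no auxiliary; on convergence and catalytic stereocontrol it is the better plan. Against it here: β-substituted alkenyl pinacol boronates tend to transfer the alkenyl group directly instead of undergoing the metallate shift; A5 is a doubly ortho-substituted triflate; and oxidation of the C–B bond, unmasking of the ring A phenol and closure of O1–C2 must follow. The boron-bearing carbon of A3 has the spatial arrangement of C2 of the target, so a closure by the ring A phenol that inverts this centre would give the cis ring. The closure would therefore have to pass through the ionised benzylic centre and rely on the trans preference, or the Z isomer of A4 would be needed. Comparison: structurally it builds the same core from three pieces where the chosen plan uses two. Mechanistically it relies on a less established metallate shift where the chosen plan relies on a closed aldol transition state. In step count to the core the two are about equal, and the chosen plan is the safer in relative configuration.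

Alternative 3: The cut is the O1–C2 bond. In the forward step DDQ dehydrogenates the para-hydroxybenzylic methylene of ring B in the diarylpropanol A8 to a para-quinone methide, and the ortho phenol of ring A adds to its exocyclic carbon, rearomatising ring B and closing the dihydrofuran to A7. In its favour: only the C3 centre has to be made beforehand, the phenols stay unprotected, and the sequence to the core is short; on protecting-group and step economy it is the better plan. Against it here: DDQ acts on a substrate with two free, electron-rich phenols; A7 still has a para-hydroxybenzylic C2–H and can be oxidised on to the benzofuran; ring A could form an ortho-quinone methide at C3 and erode the only preset centre; the trans ring rests on substrate control; and the free ring B phenol would have to be protected again before any strongly basic chain-building chemistry. Comparison: in structure it reaches a core equivalent to 16 with an ester in place of the aldehyde. In mechanism it is oxidative and under thermodynamic control, whereas the chosen plan is redox-neutral and stereospecific at C2. In step economy Alternative 3 is shorter, and in certainty of configuration the chosen plan is stronger.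

Key step: step 14

## Route

Step 1
Reactants: 1 4-fluoro-3-methoxybenzonitrile
Product: 2 4-fluoro-3-methoxy-5-(4,4,5,5-tetramethyl-1,3,2-dioxaborolan-2-yl)benzonitrile
Conditions: [Ir(OMe)(cod)]2 (1.5 mol %), 4,4'-di-tert-butyl-2,2'-bipyridine (3 mol %), B2pin2 (1.0 equiv), THF, 60 °C
Reagents that add atoms: bis(pinacolato)diboron, CC1(C)OB(OC1(C)C)B1OC(C)(C)C(C)(C)O1
Why: Iridium-catalysed aromatic C–H borylation is governed by sterics and C–H acidity: C2 is flanked by cyano and methoxy, C6 lies next to cyano and para to the donor methoxy, whereas C5 is adjacent only to the small, acidifying fluorine, so borylation should occur at C5.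

Step 2
Reactants: 2 the C5 boronate; 3 tert-butyl bromoacetate
Product: 4 tert-butyl 2-(5-cyano-2-fluoro-3-methoxyphenyl)acetate
Conditions: Pd(OAc)2 (3 mol %), P(o-tol)3 (9 mol %), K3PO4, THF/H2O, 20 °C
Reagents that add atoms: none
Why: Suzuki–Miyaura sp2–sp3 coupling: oxidative addition of the α-bromo ester to zerovalent palladium gives a palladium enolate that transmetalates with the boronate and reductively eliminates to the arylacetate; the tert-butyl ester and the aryl fluoride tolerate phosphate at room temperature.

Step 3
Reactants: 4 the tert-butyl arylacetate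
Product: 5 2-(5-cyano-2-fluoro-3-methoxyphenyl)acetic acid
Conditions: CF3CO2H/CH2Cl2 (1:3), 0 → 20 °C
Reagents that add atoms: none
Why: Acidolysis of the tert-butyl ester (loss of 2-methylpropene) frees the acid without hydroxide, which could attack the cyano-activated aryl fluoride.

Step 4
Reactants: 5 the arylacetic acid; 6 (R)-4-benzyl-1,3-oxazolidin-2-one
Product: 8 (R)-4-benzyl-3-[2-(5-cyano-2-fluoro-3-methoxyphenyl)acetyl]-1,3-oxazolidin-2-one, via mixed pivalic anhydride 7 (not isolated)
Conditions: tBuCOCl, Et3N, THF, −20 °C; then 6, LiCl, 20 °C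
Reagents that add atoms: none
Why: N-Acylation of the oxazolidinone through the mixed anhydride under LiCl/Et3N avoids strong base at the acidic benzylic position; the auxiliary attacks the less hindered acyl group of 7.

Step 5
Reactants: 9 vanillin (4-hydroxy-3-methoxybenzaldehyde)
Product: 10 4-(allyloxy)-3-methoxybenzaldehyde
Conditions: allyl bromide, K2CO3, acetone, 56 °C
Reagents that add atoms: allyl bromide, C=CCBr
Why: Williamson etherification of the phenoxide; the allyl ether is chosen because zerovalent palladium later removes it together with the allyl ester, so that no acid is needed near the end.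

Step 6
Reactants: 8 the arylacetyl imide; 10 the ring B aldehyde
Product: 12 (R)-3-[(2R,3R)-3-[4-(allyloxy)-3-methoxyphenyl]-2-(5-cyano-2-fluoro-3-methoxyphenyl)-3-hydroxypropanoyl]-4-benzyl-1,3-oxazolidin-2-one, via dibutylboron Z-enolate 11 (not isolated)
Conditions: Bu2BOTf, iPr2NEt, CH2Cl2, 0 °C; 10, −78 → 0 °C; pH 7 phosphate buffer, MeOH, 30% H2O2, 0 °C
Reagents that add atoms: none
Why: Evans syn-aldol reaction: the Z boron enolate 11 reacts through a chair Zimmerman–Traxler transition state on the face away from the benzyl group of the (R)-auxiliary, which sets both new centres as 2R,3R (syn); they become C3 (S) and C2 (R) of the dihydrobenzofuran.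

Step 7
Reactants: 12 the syn-aldol imide
Product: 13 3-[(1R,2S)-1-[4-(allyloxy)-3-methoxyphenyl]-1,3-dihydroxypropan-2-yl]-4-fluoro-5-methoxybenzonitrile
Conditions: LiBH4, H2O (1 equiv), THF, 0 °C
Reagents that add atoms: none
Why: Reductive removal of the auxiliary: borohydride attacks the exocyclic imide carbonyl while nitrile and aryl fluoride are inert at 0 °C, and no stereocentre is touched; removing the carbonyl here excludes retro-aldol cleavage in the basic ring closure.

Step 8
Reactants: 13 the 1,3-diol
Product: 14 3-[(1R,2S)-1-[4-(allyloxy)-3-methoxyphenyl]-1-hydroxy-3-[(triisopropylsilyl)oxy]propan-2-yl]-4-fluoro-5-methoxybenzonitrile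
Conditions: iPr3SiCl, imidazole, CH2Cl2, 0 → 20 °C
Reagents that add atoms: triisopropylsilyl chloride, CC(C)[Si](Cl)(C(C)C)C(C)C
Why: Silylation with the bulky chloride is selective for the primary over the hindered secondary benzylic hydroxyl; the triisopropylsilyl group is chosen for its slow oxygen-to-oxygen migration and its stability to the later bases.

Step 9
Reactants: 14 the mono-silylated diol
Product: 15 (2R,3S)-2-[4-(allyloxy)-3-methoxyphenyl]-7-methoxy-3-{[(triisopropylsilyl)oxy]methyl}-2,3-dihydro-1-benzofuran-5-carbonitrile
Conditions: KN(SiMe3)2 (1.1 equiv), THF, −20 → 20 °C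
Reagents that add atoms: none
Why: Intramolecular SNAr: the potassium alkoxide adds 5-exo to the fluorine-bearing carbon, the Meisenheimer intermediate is stabilised by the para cyano group, and fluoride leaves; the C2–O bond is never broken, so the syn-aldol configuration is retained and gives the trans ring.

Step 10
Reactants: 15 the 5-carbonitrile
Product: 16 (2R,3S)-2-[4-(allyloxy)-3-methoxyphenyl]-7-methoxy-3-{[(triisopropylsilyl)oxy]methyl}-2,3-dihydro-1-benzofuran-5-carbaldehyde
Conditions: iBu2AlH (1.3 equiv), CH2Cl2, −78 °C; aq. potassium sodium tartrate, 20 °C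
Reagents that add atoms: water, O
Why: Partial reduction of the aryl nitrile by iBu2AlH stops at the imine oxidation level, and hydrolytic work-up delivers the aldehyde; the ethers and the silyl ether are inert.

Step 11
Reactants: 16 the 5-carbaldehyde; 17 malonic acid
Product: 18 (E)-3-[(2R,3S)-2-[4-(allyloxy)-3-methoxyphenyl]-7-methoxy-3-{[(triisopropylsilyl)oxy]methyl}-2,3-dihydro-1-benzofuran-5-yl]prop-2-enoic acid
Conditions: pyridine, piperidine (cat.), 90 °C
Reagents that add atoms: none
Why: Knoevenagel–Doebner condensation: amine-catalysed condensation followed by decarboxylation in pyridine gives the thermodynamically favoured E acid in one operation under non-acidic conditions.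

Step 12
Reactants: 19 2,2,6-trimethyl-4H-1,3-dioxin-4-one; 20 acetyl chloride
Product: 21 2,2-dimethyl-6-(2-oxopropyl)-4H-1,3-dioxin-4-one
Conditions: 19 (2 equiv), LiN(SiMe3)2 (2 equiv), THF, −78 °C; 20 (1 equiv), −78 → −20 °C
Reagents that add atoms: none
Why: γ-Deprotonation gives the lithium dienolate, which is C-acylated at the terminal carbon (Claisen-type acylation); the dienolate is used in excess because the product is the stronger acid.

Step 13
Reactants: 18 the E-cinnamic acid; 21 the keto-dioxinone
Product: 23 6-[(E)-6-{(2R,3S)-2-[4-(allyloxy)-3-methoxyphenyl]-7-methoxy-3-{[(triisopropylsilyl)oxy]methyl}-2,3-dihydro-1-benzofuran-5-yl}-2,4-dioxohex-5-en-1-yl]-2,2-dimethyl-4H-1,3-dioxin-4-one, via acyl imidazolide 22 (not isolated)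
Conditions: 1,1'-carbonyldiimidazole, THF, 20 °C; then added to 21 (3.5 equiv)/LiN(iPr)2 (7 equiv), THF, −78 → −40 °C; aq. NH4Cl
Reagents that add atoms: none
Why: Claisen-type C-acylation: the dianion of 21 reacts through its terminal, last-formed carbanion with imidazolide 22; a hard lithium enolate and a reactive acyl donor favour 1,2- over 1,4-addition, and the para oxygen of ring A lowers the electrophilicity of the β-carbon.

Step 14
Reactants: 23 the diketo-dioxinone; 24 allyl alcohol
Product: 28 allyl 2,4-dihydroxy-6-[(E)-2-{(2R,3S)-2-[4-(allyloxy)-3-methoxyphenyl]-7-methoxy-3-{[(triisopropylsilyl)oxy]methyl}-2,3-dihydro-1-benzofuran-5-yl}ethenyl]benzoate, via acylketene 25 (not isolated), via triketo allyl ester 26 (not isolated), via cyclic aldol 27 (not isolated)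
Conditions: 24 (5 equiv), PhMe, 110 °C; concentrate; Cs2CO3, CH2Cl2/allyl alcohol, 20 °C; 1 M HCl
Reagents that add atoms: none
Why: At 110 °C the dioxinone of 23 undergoes retro-[4+2] fragmentation with loss of acetone to acylketene 25, and O–H addition of 24, used in excess so that capture outruns self-trapping by the enols, gives the 3,5,7-triketo ester 26. Cs2CO3 then deprotonates chain C2, the methylene flanked by the ester and the chain C3 ketone, and this enolate adds to the chain C7 enone carbonyl in a 6-(enolexo)-exo-trig aldol closure that forms the one new ring bond and gives 27. E1cB loss of water and two enolisations, completed on acidification, aromatise ring C to 28; the chain C3 and C5 oxygens end as the two meta hydroxyls, the ester stays on the ring carbon next to the styryl carbon, and the chain C8=C9 alkene, which takes no part, becomes the E bridge. The closest known reaction type is the thermolysis of diketo-dioxinones with alcohol capture followed by base-mediated aldol aromatisation to 6-substituted 2,4-dihydroxybenzoates, of which an alkenyl group on the terminal ketone is an uncommon variant. No stereocentre is created, since the two new centres of 27 vanish on aromatisation, and ring positions C2 and C3 of the dihydrobenzofuran carry no hydrogen that carbonate can remove. The selectivity needed is aldol closure from chain C2 to C7 over Claisen closure from chain C6 to C1, lactonisation of the chain C5 enol oxygen onto C1, and oxygen or carbon conjugate addition to chain C9. The weakly electrophilic alkyl ester and the mild carbonate base disfavour the two acylations, the conjugate additions are reversible whereas dehydration to the arene is not, and O1 of ring A donates into the enone and lowers the electrophilicity of chain C9.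

Step 15
Reactants: 28 the allyl resorcylate
Product: 30 5-[(E)-2-{(2R,3S)-2-(4-hydroxy-3-methoxyphenyl)-7-methoxy-3-{[(triisopropylsilyl)oxy]methyl}-2,3-dihydro-1-benzofuran-5-yl}ethenyl]benzene-1,3-diol, via resorcylic acid 29 (not isolated)
Conditions: Pd(PPh3)4 (5 mol %), morpholine (10 equiv), THF, 20 → 40 °C; then AcOH, dioxane/H2O, 90 °C
Reagents that add atoms: none
Why: Zerovalent palladium ionises both the allyl ester and the allyl aryl ether to π-allyl complexes that morpholine captures (Tsuji–Trost deallylation), which frees acid 29; 2,4-dihydroxybenzoic acids lose CO2 on warming through ipso protonation of the electron-rich ring, so neither strong acid nor strong base is involved.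

Step 16
Reactants: 30 the silyl ether of the target
Product: 31 gnetofuran A, 5-[(E)-2-[(2R,3S)-2-(4-hydroxy-3-methoxyphenyl)-3-(hydroxymethyl)-7-methoxy-2,3-dihydro-1-benzofuran-5-yl]ethenyl]benzene-1,3-diol
Conditions: Bu4NF, AcOH, THF, 0 → 20 °C
Reagents that add atoms: none
Why: Fluoride cleaves the primary silyl ether (strong Si–F bond); buffering with acetic acid avoids phenoxides of the oxidisable stilbene polyphenol, and no stereocentre is affected.

## Compound list

1 | 4-fluoro-3-methoxybenzonitrile | COc1cc(C#N)ccc1F | starting material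
2 | 4-fluoro-3-methoxy-5-(4,4,5,5-tetramethyl-1,3,2-dioxaborolan-2-yl)benzonitrile | COc1cc(C#N)cc(B2OC(C)(C)C(C)(C)O2)c1F | intermediate
3 | tert-butyl bromoacetate | CC(C)(C)OC(=O)CBr | starting material
4 | tert-butyl 2-(5-cyano-2-fluoro-3-methoxyphenyl)acetate | COc1cc(C#N)cc(CC(=O)OC(C)(C)C)c1F | intermediate
5 | 2-(5-cyano-2-fluoro-3-methoxyphenyl)acetic acid | COc1cc(C#N)cc(CC(=O)O)c1F | intermediate
6 | (R)-4-benzyl-1,3-oxazolidin-2-one | O=C1N[C@H](Cc2ccccc2)CO1 | starting material
7 | 2-(5-cyano-2-fluoro-3-methoxyphenyl)acetic pivalic anhydride (not isolated) | COc1cc(C#N)cc(CC(=O)OC(=O)C(C)(C)C)c1F | intermediate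
8 | (R)-4-benzyl-3-[2-(5-cyano-2-fluoro-3-methoxyphenyl)acetyl]-1,3-oxazolidin-2-one | COc1cc(C#N)cc(CC(=O)N2[C@H](Cc3ccccc3)COC2=O)c1F | intermediate
9 | vanillin (4-hydroxy-3-methoxybenzaldehyde) | COc1cc(C=O)ccc1O | starting material
10 | 4-(allyloxy)-3-methoxybenzaldehyde | COc1cc(C=O)ccc1OCC=C | intermediate
11 | dibutylboron Z-enolate of 8 (not isolated) | CCCCB(CCCC)O/C(=C\c1cc(C#N)cc(OC)c1F)N1[C@H](Cc2ccccc2)COC1=O | intermediate
12 | (R)-3-[(2R,3R)-3-[4-(allyloxy)-3-methoxyphenyl]-2-(5-cyano-2-fluoro-3-methoxyphenyl)-3-hydroxypropanoyl]-4-benzyl-1,3-oxazolidin-2-one | O=C(N1[C@H](Cc2ccccc2)COC1=O)[C@H](c1cc(C#N)cc(OC)c1F)[C@@H](O)c1ccc(OCC=C)c(OC)c1 | intermediate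
13 | 3-[(1R,2S)-1-[4-(allyloxy)-3-methoxyphenyl]-1,3-dihydroxypropan-2-yl]-4-fluoro-5-methoxybenzonitrile | OC[C@H](c1cc(C#N)cc(OC)c1F)[C@@H](O)c1ccc(OCC=C)c(OC)c1 | intermediate
14 | 3-[(1R,2S)-1-[4-(allyloxy)-3-methoxyphenyl]-1-hydroxy-3-[(triisopropylsilyl)oxy]propan-2-yl]-4-fluoro-5-methoxybenzonitrile | CC(C)[Si](OC[C@H](c1cc(C#N)cc(OC)c1F)[C@@H](O)c1ccc(OCC=C)c(OC)c1)(C(C)C)C(C)C | intermediate
15 | (2R,3S)-2-[4-(allyloxy)-3-methoxyphenyl]-7-methoxy-3-{[(triisopropylsilyl)oxy]methyl}-2,3-dihydro-1-benzofuran-5-carbonitrile | C=CCOc1ccc([C@@H]2Oc3c(OC)cc(C#N)cc3[C@H]2CO[Si](C(C)C)(C(C)C)C(C)C)cc1OC | intermediate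
16 | (2R,3S)-2-[4-(allyloxy)-3-methoxyphenyl]-7-methoxy-3-{[(triisopropylsilyl)oxy]methyl}-2,3-dihydro-1-benzofuran-5-carbaldehyde | C=CCOc1ccc([C@@H]2Oc3c(OC)cc(C=O)cc3[C@H]2CO[Si](C(C)C)(C(C)C)C(C)C)cc1OC | intermediate
17 | malonic acid | OC(=O)CC(=O)O | starting material
18 | (E)-3-[(2R,3S)-2-[4-(allyloxy)-3-methoxyphenyl]-7-methoxy-3-{[(triisopropylsilyl)oxy]methyl}-2,3-dihydro-1-benzofuran-5-yl]prop-2-enoic acid | C=CCOc1ccc([C@@H]2Oc3c(OC)cc(/C=C/C(=O)O)cc3[C@H]2CO[Si](C(C)C)(C(C)C)C(C)C)cc1OC | intermediate
19 | 2,2,6-trimethyl-4H-1,3-dioxin-4-one | CC1=CC(=O)OC(C)(C)O1 | starting material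
20 | acetyl chloride | CC(=O)Cl | starting material
21 | 2,2-dimethyl-6-(2-oxopropyl)-4H-1,3-dioxin-4-one | CC(=O)CC1=CC(=O)OC(C)(C)O1 | intermediate
22 | 1-[(E)-3-{(2R,3S)-2-[4-(allyloxy)-3-methoxyphenyl]-7-methoxy-3-{[(triisopropylsilyl)oxy]methyl}-2,3-dihydro-1-benzofuran-5-yl}prop-2-enoyl]-1H-imidazole (not isolated) | C=CCOc1ccc([C@@H]2Oc3c(OC)cc(/C=C/C(=O)n4ccnc4)cc3[C@H]2CO[Si](C(C)C)(C(C)C)C(C)C)cc1OC | intermediate
23 | 6-[(E)-6-{(2R,3S)-2-[4-(allyloxy)-3-methoxyphenyl]-7-methoxy-3-{[(triisopropylsilyl)oxy]methyl}-2,3-dihydro-1-benzofuran-5-yl}-2,4-dioxohex-5-en-1-yl]-2,2-dimethyl-4H-1,3-dioxin-4-one | C=CCOc1ccc([C@@H]2Oc3c(OC)cc(/C=C/C(=O)CC(=O)CC4=CC(=O)OC(C)(C)O4)cc3[C@H]2CO[Si](C(C)C)(C(C)C)C(C)C)cc1OC | intermediate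
24 | allyl alcohol (prop-2-en-1-ol) | C=CCO | starting material
25 | (E)-9-{(2R,3S)-2-[4-(allyloxy)-3-methoxyphenyl]-7-methoxy-3-{[(triisopropylsilyl)oxy]methyl}-2,3-dihydro-1-benzofuran-5-yl}nona-1,8-diene-1,3,5,7-tetrone, the acylketene (not isolated) | C=CCOc1ccc([C@@H]2Oc3c(OC)cc(/C=C/C(=O)CC(=O)CC(=O)C=C=O)cc3[C@H]2CO[Si](C(C)C)(C(C)C)C(C)C)cc1OC | intermediate
26 | allyl (E)-9-{(2R,3S)-2-[4-(allyloxy)-3-methoxyphenyl]-7-methoxy-3-{[(triisopropylsilyl)oxy]methyl}-2,3-dihydro-1-benzofuran-5-yl}-3,5,7-trioxonon-8-enoate (not isolated) | C=CCOc1ccc([C@@H]2Oc3c(OC)cc(/C=C/C(=O)CC(=O)CC(=O)CC(=O)OCC=C)cc3[C@H]2CO[Si](C(C)C)(C(C)C)C(C)C)cc1OC | intermediate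
27 | allyl 2-hydroxy-4,6-dioxo-2-[(E)-2-{(2R,3S)-2-[4-(allyloxy)-3-methoxyphenyl]-7-methoxy-3-{[(triisopropylsilyl)oxy]methyl}-2,3-dihydro-1-benzofuran-5-yl}ethenyl]cyclohexane-1-carboxylate, mixture at the two transient ring centres (not isolated) | C=CCOc1ccc([C@@H]2Oc3c(OC)cc(/C=C/C4(O)CC(=O)CC(=O)C4C(=O)OCC=C)cc3[C@H]2CO[Si](C(C)C)(C(C)C)C(C)C)cc1OC | intermediate
28 | allyl 2,4-dihydroxy-6-[(E)-2-{(2R,3S)-2-[4-(allyloxy)-3-methoxyphenyl]-7-methoxy-3-{[(triisopropylsilyl)oxy]methyl}-2,3-dihydro-1-benzofuran-5-yl}ethenyl]benzoate | C=CCOc1ccc([C@@H]2Oc3c(OC)cc(/C=C/c4cc(O)cc(O)c4C(=O)OCC=C)cc3[C@H]2CO[Si](C(C)C)(C(C)C)C(C)C)cc1OC | intermediate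
29 | 2,4-dihydroxy-6-[(E)-2-{(2R,3S)-2-(4-hydroxy-3-methoxyphenyl)-7-methoxy-3-{[(triisopropylsilyl)oxy]methyl}-2,3-dihydro-1-benzofuran-5-yl}ethenyl]benzoic acid (not isolated) | COc1cc([C@@H]2Oc3c(OC)cc(/C=C/c4cc(O)cc(O)c4C(=O)O)cc3[C@H]2CO[Si](C(C)C)(C(C)C)C(C)C)ccc1O | intermediate
30 | 5-[(E)-2-{(2R,3S)-2-(4-hydroxy-3-methoxyphenyl)-7-methoxy-3-{[(triisopropylsilyl)oxy]methyl}-2,3-dihydro-1-benzofuran-5-yl}ethenyl]benzene-1,3-diol | COc1cc([C@@H]2Oc3c(OC)cc(/C=C/c4cc(O)cc(O)c4)cc3[C@H]2CO[Si](C(C)C)(C(C)C)C(C)C)ccc1O | intermediate
31 | gnetofuran A, 5-[(E)-2-[(2R,3S)-2-(4-hydroxy-3-methoxyphenyl)-3-(hydroxymethyl)-7-methoxy-2,3-dihydro-1-benzofuran-5-yl]ethenyl]benzene-1,3-diol | COc1cc([C@@H]2Oc3c(OC)cc(/C=C/c4cc(O)cc(O)c4)cc3[C@H]2CO)ccc1O | target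

## Step count and least certain steps

Total: 16 steps. Longest linear sequence: 14 steps (steps 1, 2, 3, 4, 6, 7, 8, 9, 10, 11, 13, 14, 15, 16). Steps 5 and 12 are side branches.

Step 14 (key step). The triketo ester may fold in other modes: Claisen closure of chain C6 onto the ester, lactonisation through the chain C5 enol oxygen, or conjugate addition of a diketone enol to the enone. Ketene capture may also be incomplete. The chain offers several nucleophilic and electrophilic sites of similar reactivity, and an enone terminus has little precedent. Fallback: set out from 23 and reverse the order of unmasking and ring closure. A catalytic amine base (Et3N, CH2Cl2, 20 °C) should induce the same aldol bond while the dioxinone is intact, the nucleophile being the dioxinone ring carbon next to its carbonyl group. After dehydration this gives 7-hydroxy-2,2-dimethyl-5-[(E)-2-{(2R,3S)-2-[4-(allyloxy)-3-methoxyphenyl]-7-methoxy-3-{[(triisopropylsilyl)oxy]methyl}-2,3-dihydro-1-benzofuran-5-yl}ethenyl]-4H-1,3-benzodioxin-4-one F1. Its carboxyl carbon is locked in the acetonide, so neither Claisen closure nor lactonisation is possible. Opening of F1 with allyl alcohol and Cs2CO3 at 60 °C comes back to the route at 28.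

Step 13. The dianion may add in conjugate fashion to the unsaturated acyl donor, or be quenched by proton transfer from imidazole and from the more acidic product before acylation is complete. Fallback: set out from 16 and 21 and replace the acylation by a polyanion aldol condensation. The dianion of 21 is acetylated with N-acetylimidazole to 6-(2,4-dioxopentyl)-2,2-dimethyl-4H-1,3-dioxin-4-one F2. Its trianion (LiN(iPr)2, THF, −78 °C) should add through the terminal methyl carbon to aldehyde 16, which has no conjugate position, to give 6-[6-{(2R,3S)-2-[4-(allyloxy)-3-methoxyphenyl]-7-methoxy-3-{[(triisopropylsilyl)oxy]methyl}-2,3-dihydro-1-benzofuran-5-yl}-6-hydroxy-2,4-dioxohexyl]-2,2-dimethyl-4H-1,3-dioxin-4-one F3. Dehydration (MeSO2Cl, Et3N) to the conjugated E enone comes back to the route at 23.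

Step 9. Under the basic conditions the silyl group may migrate from the primary to the secondary oxygen before ring closure, after which the primary alkoxide would close the isomeric five-membered ring. Fallback: set out from 13 with a protecting group that cannot migrate. Tritylation of the primary hydroxyl (Ph3CCl, pyridine) gives 3-[(1R,2S)-1-[4-(allyloxy)-3-methoxyphenyl]-1-hydroxy-3-(trityloxy)propan-2-yl]-4-fluoro-5-methoxybenzonitrile F4. The same alkoxide closure gives (2R,3S)-2-[4-(allyloxy)-3-methoxyphenyl]-7-methoxy-3-[(trityloxy)methyl]-2,3-dihydro-1-benzofuran-5-carbonitrile F5. Aqueous acetic acid at 50 °C removes the trityl group to give (2R,3S)-2-[4-(allyloxy)-3-methoxyphenyl]-3-(hydroxymethyl)-7-methoxy-2,3-dihydro-1-benzofuran-5-carbonitrile F6, and silylation (iPr3SiCl, imidazole) comes back to the route at 15.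

Step 1. Borylation next to the small cyano group (C6) may compete with borylation at C5 and give regioisomeric boronates that are hard to separate. Fallback: set out from 1 and let a branched group at C1 close both of its ortho positions. Reduction with iBu2AlH gives 4-fluoro-3-methoxybenzaldehyde F7 (itself a catalogue compound). Acetalisation with ethylene glycol gives 2-(4-fluoro-3-methoxyphenyl)-1,3-dioxolane F8. Iridium-catalysed borylation can then only give 2-[4-fluoro-3-methoxy-5-(4,4,5,5-tetramethyl-1,3,2-dioxaborolan-2-yl)phenyl]-1,3-dioxolane F9. Coupling with 3 as in step 2 gives tert-butyl 2-[5-(1,3-dioxolan-2-yl)-2-fluoro-3-methoxyphenyl]acetate F10. Dilute aqueous HCl in THF frees tert-butyl 2-(2-fluoro-5-formyl-3-methoxyphenyl)acetate F11, and oxidative ammonolysis of the aldehyde (I2, aqueous NH3, THF) restores the nitrile and comes back to the route at 4.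

Step 15. The π-allyl palladium intermediate may C-allylate the electron-rich resorcinol if capture by the amine is slow. During warming, the free carboxylic acid may add across the neighbouring stilbene double bond in competition with loss of CO2. Fallback: set out from 28 and decarboxylate last, in water. Desilylation first (Bu4NF, AcOH, THF) gives allyl 2,4-dihydroxy-6-[(E)-2-{(2R,3S)-2-[4-(allyloxy)-3-methoxyphenyl]-3-(hydroxymethyl)-7-methoxy-2,3-dihydro-1-benzofuran-5-yl}ethenyl]benzoate F12. Pd(PPh3)4 and morpholine in aqueous THF then give 2,4-dihydroxy-6-[(E)-2-{(2R,3S)-2-(4-hydroxy-3-methoxyphenyl)-3-(hydroxymethyl)-7-methoxy-2,3-dihydro-1-benzofuran-5-yl}ethenyl]benzoic acid F13. As a water-soluble resorcylic acid, F13 should lose CO2 in a warm, weakly acidic aqueous buffer at a lower temperature than in an organic medium, which comes back to the route at 31.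

## Further compounds

F1 | step 14 | 7-hydroxy-2,2-dimethyl-5-[(E)-2-{(2R,3S)-2-[4-(allyloxy)-3-methoxyphenyl]-7-methoxy-3-{[(triisopropylsilyl)oxy]methyl}-2,3-dihydro-1-benzofuran-5-yl}ethenyl]-4H-1,3-benzodioxin-4-one | C=CCOc1ccc([C@@H]2Oc3c(OC)cc(/C=C/c4cc(O)cc5OC(C)(C)OC(=O)c45)cc3[C@H]2CO[Si](C(C)C)(C(C)C)C(C)C)cc1OC
F2 | step 13 | 6-(2,4-dioxopentyl)-2,2-dimethyl-4H-1,3-dioxin-4-one | CC(=O)CC(=O)CC1=CC(=O)OC(C)(C)O1
F3 | step 13 | 6-[6-{(2R,3S)-2-[4-(allyloxy)-3-methoxyphenyl]-7-methoxy-3-{[(triisopropylsilyl)oxy]methyl}-2,3-dihydro-1-benzofuran-5-yl}-6-hydroxy-2,4-dioxohexyl]-2,2-dimethyl-4H-1,3-dioxin-4-one (both carbinol epimers) | C=CCOc1ccc([C@@H]2Oc3c(OC)cc(C(O)CC(=O)CC(=O)CC4=CC(=O)OC(C)(C)O4)cc3[C@H]2CO[Si](C(C)C)(C(C)C)C(C)C)cc1OC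
F4 | step 9 | 3-[(1R,2S)-1-[4-(allyloxy)-3-methoxyphenyl]-1-hydroxy-3-(trityloxy)propan-2-yl]-4-fluoro-5-methoxybenzonitrile | c1ccccc1C(c1ccccc1)(c1ccccc1)OC[C@H](c1cc(C#N)cc(OC)c1F)[C@@H](O)c1ccc(OCC=C)c(OC)c1
F5 | step 9 | (2R,3S)-2-[4-(allyloxy)-3-methoxyphenyl]-7-methoxy-3-[(trityloxy)methyl]-2,3-dihydro-1-benzofuran-5-carbonitrile | C=CCOc1ccc([C@@H]2Oc3c(OC)cc(C#N)cc3[C@H]2COC(c4ccccc4)(c4ccccc4)c4ccccc4)cc1OC
F6 | step 9 | (2R,3S)-2-[4-(allyloxy)-3-methoxyphenyl]-3-(hydroxymethyl)-7-methoxy-2,3-dihydro-1-benzofuran-5-carbonitrile | C=CCOc1ccc([C@@H]2Oc3c(OC)cc(C#N)cc3[C@H]2CO)cc1OC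
F7 | step 1 | 4-fluoro-3-methoxybenzaldehyde | COc1cc(C=O)ccc1F
F8 | step 1 | 2-(4-fluoro-3-methoxyphenyl)-1,3-dioxolane | COc1cc(C2OCCO2)ccc1F
F9 | step 1 | 2-[4-fluoro-3-methoxy-5-(4,4,5,5-tetramethyl-1,3,2-dioxaborolan-2-yl)phenyl]-1,3-dioxolane | COc1cc(C2OCCO2)cc(B3OC(C)(C)C(C)(C)O3)c1F
F10 | step 1 | tert-butyl 2-[5-(1,3-dioxolan-2-yl)-2-fluoro-3-methoxyphenyl]acetate | COc1cc(C2OCCO2)cc(CC(=O)OC(C)(C)C)c1F
F11 | step 1 | tert-butyl 2-(2-fluoro-5-formyl-3-methoxyphenyl)acetate | COc1cc(C=O)cc(CC(=O)OC(C)(C)C)c1F
F12 | step 15 | allyl 2,4-dihydroxy-6-[(E)-2-{(2R,3S)-2-[4-(allyloxy)-3-methoxyphenyl]-3-(hydroxymethyl)-7-methoxy-2,3-dihydro-1-benzofuran-5-yl}ethenyl]benzoate | C=CCOc1ccc([C@@H]2Oc3c(OC)cc(/C=C/c4cc(O)cc(O)c4C(=O)OCC=C)cc3[C@H]2CO)cc1OC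
F13 | step 15 | 2,4-dihydroxy-6-[(E)-2-{(2R,3S)-2-(4-hydroxy-3-methoxyphenyl)-3-(hydroxymethyl)-7-methoxy-2,3-dihydro-1-benzofuran-5-yl}ethenyl]benzoic acid | COc1cc([C@@H]2Oc3c(OC)cc(/C=C/c4cc(O)cc(O)c4C(=O)O)cc3[C@H]2CO)ccc1O
A1 | alternative 1 | 1-oxo-1-(pyrrolidin-1-yl)propan-2-yl (2R,3R)-5-bromo-7-methoxy-2-{3-methoxy-4-[(triisopropylsilyl)oxy]phenyl}-2,3-dihydro-1-benzofuran-3-carboxylate (the SMILES of A1 and A2 omit the configuration of the lactamide auxiliary) | COc1cc([C@@H]2Oc3c(OC)cc(Br)cc3[C@H]2C(=O)OC(C)C(=O)N4CCCC4)ccc1O[Si](C(C)C)(C(C)C)C(C)C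
A2 | alternative 1 | 1-oxo-1-(pyrrolidin-1-yl)propan-2-yl 2-[5-bromo-3-methoxy-2-({3-methoxy-4-[(triisopropylsilyl)oxy]benzyl}oxy)phenyl]-2-diazoacetate | COc1cc(COc2c(OC)cc(Br)cc2C(=[N+]=[N-])C(=O)OC(C)C(=O)N2CCCC2)ccc1O[Si](C(C)C)(C(C)C)C(C)C
A3 | alternative 2 | methyl 3-[(2S,3R)-1-[(tert-butyldimethylsilyl)oxy]-3-[3-methoxy-4-(methoxymethoxy)phenyl]-3-(4,4,5,5-tetramethyl-1,3,2-dioxaborolan-2-yl)propan-2-yl]-5-methoxy-4-(methoxymethoxy)benzoate | COCOc1ccc([C@H](B2OC(C)(C)C(C)(C)O2)[C@H](CO[Si](C)(C)C(C)(C)C)c2cc(C(=O)OC)cc(OC)c2OCOC)cc1OC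
A4 | alternative 2 | (E)-tert-butyldimethyl{[3-(4,4,5,5-tetramethyl-1,3,2-dioxaborolan-2-yl)prop-2-en-1-yl]oxy}silane | CC(C)(C)[Si](C)(C)OC/C=C/B1OC(C)(C)C(C)(C)O1
A5 | alternative 2 | methyl 3-methoxy-4-(methoxymethoxy)-5-{[(trifluoromethyl)sulfonyl]oxy}benzoate | COCOc1c(OC)cc(C(=O)OC)cc1OS(=O)(=O)C(F)(F)F
A6 | alternative 2 | [3-methoxy-4-(methoxymethoxy)phenyl]lithium | [Li]c1ccc(OCOC)c(OC)c1
A7 | alternative 3 | methyl (2R,3S)-2-(4-hydroxy-3-methoxyphenyl)-3-(hydroxymethyl)-7-methoxy-2,3-dihydro-1-benzofuran-5-carboxylate | COc1cc([C@@H]2Oc3c(OC)cc(C(=O)OC)cc3[C@H]2CO)ccc1O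
A8 | alternative 3 | methyl 4-hydroxy-3-[(2S)-1-hydroxy-3-(4-hydroxy-3-methoxyphenyl)propan-2-yl]-5-methoxybenzoate | COc1cc(C[C@H](CO)c2cc(C(=O)OC)cc(OC)c2O)ccc1O
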